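The 4-hydroxy-2-pyridone is disconnected to a five-membered tetramic acid. Pyridone atoms N1, C2, C3, C4 and C6 are the lactam atoms of an L-tyrosine-derived 3-acetyl-5-(4-hydroxybenzyl)pyrrolidine-2,4-dione, and pyridone C5, the carbon that carries the six-membered carbocycle, is its benzylic CH2. One enzymatic oxidation moves the C4 carbonyl carbon from the ring CH onto that benzylic carbon: the C4–C5 bond forms, the ring grows to six members and aromatises. The precursor needs two steps from L-tyrosine methyl ester. Afterwards the phenol ring becomes the cis-1,4-diol, the nitrogen is hydroxylated and the acetyl group is condensed with an (R)-dienal made from butanal.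

Key step: step 3

Remark on the structures: the target is read as the 8R, all-E trienoyl chain and a cis-1,4-diol on the cyclohexane (both hydroxyls on one face, the secondary hydroxyl trans to the pyridone); the tetramic acid from L-tyrosine is 5S; no structure needed correction.

Assumption: a ring-expanding P450 of the tenellin-pathway type (or a homologue found by screening) turns over the 3-acetyl analogue of its natural 3-polyenoyl substrate; the precursor is therefore kept as the free phenol, free NH and 5S-configured compound, with a room-temperature cyclisation to protect that centre.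

Step 1
Reactants: 1 L-tyrosine methyl ester; 2 2,2,6-trimethyl-4H-1,3-dioxin-4-one
Product: 4 methyl N-(3-oxobutanoyl)-L-tyrosinate, via acetylketene 3 (not isolated)
Conditions: toluene/1,4-dioxane, 105 °C, acetone distilled off
Reagents that add atoms: none
Why: Thermal retro-[4+2] cleavage of the dioxinone releases acetylketene, which the primary amine (far more nucleophilic than the phenol) should trap as the acetoacetamide (N-acetoacetylation) without touching the stereocentre.

Step 2
Reactants: 4 methyl N-(3-oxobutanoyl)-L-tyrosinate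
Product: 5 (S)-3-acetyl-4-hydroxy-5-(4-hydroxybenzyl)-1,5-dihydro-2H-pyrrol-2-one
Conditions: NaOMe (2.2 equiv), MeOH, rt, short reaction time; then 1 M HCl
Reagents that add atoms: none
Why: Lacey–Dieckmann cyclisation, in which the acetoacetamide enolate attacks the methyl ester to close the pyrrolidine-2,4-dione; room temperature and a short reaction time are chosen to limit epimerisation of the 5S centre that the enzyme is expected to recognise.

Step 3
Reactants: 5 (S)-3-acetyl-4-hydroxy-5-(4-hydroxybenzyl)-1,5-dihydro-2H-pyrrol-2-one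
Product: 6 3-acetyl-4-hydroxy-5-(4-hydroxyphenyl)pyridin-2(1H)-one
Conditions: ring-expanding cytochrome P450 (TenA type, Beauveria bassiana) with its NADPH–cytochrome P450 reductase (yeast microsomes), NADPH (cat.), D-glucose/glucose dehydrogenase, air, potassium phosphate buffer pH 7.5 (5% DMSO), 28 °C
Reagents that add atoms: none
Why: Proposed new method: the ferryl-oxo haem abstracts a hydrogen atom from the benzylic CH2, the 4-hydroxyphenyl-stabilised radical adds to the C4 carbonyl carbon, and the resulting cyclopropyloxy radical fragments at the old C4–C5 bond, so that C4 is transferred to the benzylic carbon and an α-amino radical remains, which loses one electron and a proton to give the aromatic 2-pyridone. The closest known reaction type is the P450 ring expansion of 3-polyenoyl-5-(4-hydroxybenzyl)tetramic acids to 5-aryl-4-hydroxy-2-pyridones in fungal pyridone biosynthesis (in chemical terms a Dowd–Beckwith-type radical 1,2-acyl shift); new here is the acetyl group in place of the long acyl chain. The six-membered ring closes by 3-exo-trig radical addition followed by β-scission, that is by ring enlargement and not by a direct six-membered cyclisation. No stereocentre is created, and the C5 centre of 5 is lost. The step needs the rearrangement to outrun oxygen rebound at the benzylic radical; the free para-hydroxyl (a long-lived, delocalised radical), the free NH and the natural 5S configuration are retained so that the enzyme pocket can hold the radical over the C4 carbonyl, and homologous enzymes are to be screened for acceptance of the short chain.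

Step 4
Reactants: 6 3-acetyl-4-hydroxy-5-(4-hydroxyphenyl)pyridin-2(1H)-one
Product: 7 3-acetyl-4-hydroxy-5-(1-hydroxy-4-oxocyclohexa-2,5-dien-1-yl)pyridin-2(1H)-one
Conditions: PhI(OAc)2 (1.1 equiv), MeCN/H2O (3:1), 0 °C; crude product used at once
Reagents that add atoms: water, O
Why: Oxidative dearomatisation of a para-substituted phenol with water as the nucleophile (para-quinol formation); C3 of the pyridone is blocked by the acetyl group, so the iodine reagent finds no enolic C–H there, and the product has no stereocentre.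

Step 5
Reactants: 7 3-acetyl-4-hydroxy-5-(1-hydroxy-4-oxocyclohexa-2,5-dien-1-yl)pyridin-2(1H)-one
Product: 8 3-acetyl-4-hydroxy-5-(1-hydroxy-4-oxocyclohexyl)pyridin-2(1H)-one
Conditions: H2 (1 atm), Rh/Al2O3 (5 wt% Rh), EtOAc, rt
Reagents that add atoms: none
Why: Heterogeneous hydrogenation of the two enone C=C bonds; rhodium on alumina in a neutral aprotic solvent is chosen because it is less prone than palladium to hydrogenolysis of the doubly allylic tertiary C–O bond and to re-aromatisation.

Step 6
Reactants: 8 3-acetyl-4-hydroxy-5-(1-hydroxy-4-oxocyclohexyl)pyridin-2(1H)-one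
Product: 9 3-acetyl-5-(cis-1,4-dihydroxycyclohexyl)-4-hydroxypyridin-2(1H)-one (hydroxyls cis, secondary hydroxyl trans to the pyridone)
Conditions: NaBH4, MeOH, −40 → 0 °C; then aq. NH4Cl and dilute HCl to pH 4
Reagents that add atoms: none
Why: Borohydride reduction of a 4,4-disubstituted cyclohexanone, in which the chair with equatorial pyridonyl and axial tertiary hydroxyl takes hydride axially to give the equatorial secondary alcohol (the cis-1,4-diol) while the acetyl group is shielded as its enolate; the minor trans-diol is to be removed by crystallisation or chromatography.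

Step 7
Reactants: 9 3-acetyl-5-(cis-1,4-dihydroxycyclohexyl)-4-hydroxypyridin-2(1H)-one
Product: 11 3-acetyl-5-[cis-1,4-bis(triethylsilyloxy)cyclohexyl]-4-hydroxypyridin-2(1H)-one, via tetrakis(triethylsilyl) ether 10 (not isolated)
Conditions: Et3SiOTf (5 equiv), 2,6-lutidine, CH2Cl2, −78 → 0 °C; then MeOH/sat. aq. NaHCO3, rt
Reagents that add atoms: triethylsilyl trifluoromethanesulfonate, CC[Si](CC)(CC)OS(=O)(=O)C(F)(F)F
Why: Exhaustive silylation with the silyl triflate (which also reaches the tertiary alcohol) followed by selective solvolysis of the two labile pyridyl O–Si bonds should leave only the two alkyl silyl ethers, which removes two acidic hydroxyls before the enolate chemistry of step 14.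

Step 8
Reactants: 11 3-acetyl-5-[cis-1,4-bis(triethylsilyloxy)cyclohexyl]-4-hydroxypyridin-2(1H)-one
Product: 14 3-acetyl-5-[cis-1,4-bis(triethylsilyloxy)cyclohexyl]-1,4-dihydroxypyridin-2(1H)-one, via bis(trimethylsilyl) pyridine 12 (not isolated), via silylated pyridine N-oxide 13 (not isolated)
Conditions: (Me3Si)2NH, Me3SiCl (cat.), 110 °C, then evaporation; MoO(O2)2·DMF (1.5 equiv, prepared from MoO3, 30% H2O2 and DMF), CH2Cl2, rt; then aq. Na4EDTA, pH 4
Reagents that add atoms: oxodiperoxomolybdenum–DMF complex, O=[Mo]12(OO1)OO2.CN(C)C=O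
Why: N-Hydroxylation of a 2-pyridone through its O-silyl imidate, in which the pyridine nitrogen of the 2-silyloxypyridine attacks a peroxo oxygen of the molybdenum complex and hydrolysis of the trimethylsilyl groups gives the cyclic hydroxamic acid; no stereocentre is involved and the alkyl triethylsilyl ethers survive the neutral work-up.

Step 9
Reactants: 15 butanal
Product: 17 (2E,4R)-4-(hydroxymethyl)-N-methoxy-N-methylhex-2-enamide, via (S)-2-(hydroxymethyl)butanal 16 (not isolated)
Conditions: CH2O (37% aq.), (R)-2-[diphenyl(trimethylsilyloxy)methyl]pyrrolidine (10 mol%), pH 7 phosphate buffer, toluene, 0 °C → rt; then Ph3P=CHC(O)N(OMe)Me, CH2Cl2, rt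
Reagents that add atoms: formaldehyde, C=O; N-methoxy-N-methyl-2-(triphenylphosphoranylidene)acetamide, CON(C)C(=O)C=P(c1ccccc1)(c1ccccc1)c1ccccc1
Why: Enamine-catalysed α-hydroxymethylation, in which the bulky diarylsilyloxymethyl group of the R catalyst blocks one face of the E-enamine of butanal so that formaldehyde should add to the open face and set the S centre, followed at once by an E-selective Wittig reaction with a stabilised ylide that traps the labile β-hydroxy aldehyde before it can dehydrate or racemise.

Step 10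
Reactants: 17 (2E,4R)-4-(hydroxymethyl)-N-methoxy-N-methylhex-2-enamide
Product: 18 (2E,4R)-4-[(tert-butyldimethylsilyloxy)methyl]-N-methoxy-N-methylhex-2-enamide
Conditions: TBSCl, imidazole, CH2Cl2, rt
Reagents that add atoms: tert-butyldimethylsilyl chloride, CC(C)(C)[Si](C)(C)Cl
Why: Standard silylation of a primary alcohol, which masks the only acidic proton of the side chain for the hydride and enolate steps that follow.

Step 11
Reactants: 18 (2E,4R)-4-[(tert-butyldimethylsilyloxy)methyl]-N-methoxy-N-methylhex-2-enamide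
Product: 19 (2E,4R)-4-[(tert-butyldimethylsilyloxy)methyl]hex-2-enal
Conditions: iBu2AlH (1.2 equiv), THF, −78 °C; then aq. potassium sodium tartrate
Reagents that add atoms: none
Why: Hydride reduction of a Weinreb amide stops at the chelated tetrahedral intermediate, which releases the enal only on work-up, and at −78 °C no conjugate reduction is expected.

Step 12
Reactants: 19 (2E,4R)-4-[(tert-butyldimethylsilyloxy)methyl]hex-2-enal
Product: 20 (2E,4E,6R)-6-[(tert-butyldimethylsilyloxy)methyl]-N-methoxy-N-methylocta-2,4-dienamide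
Conditions: (EtO)2P(O)CH2C(O)N(OMe)Me, NaH, THF, 0 °C (phosphonate anion preformed)
Reagents that add atoms: diethyl [2-(methoxy(methyl)amino)-2-oxoethyl]phosphonate, CCOP(=O)(CC(=O)N(C)OC)OCC
Why: Horner–Wadsworth–Emmons olefination with the preformed sodium phosphonate, which leaves no free base to deprotonate the γ-stereocentre of the enal and should give the 2E,4E-dienamide.

Step 13
Reactants: 20 (2E,4E,6R)-6-[(tert-butyldimethylsilyloxy)methyl]-N-methoxy-N-methylocta-2,4-dienamide
Product: 21 (2E,4E,6R)-6-[(tert-butyldimethylsilyloxy)methyl]octa-2,4-dienal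
Conditions: iBu2AlH (1.2 equiv), THF, −78 °C; then aq. potassium sodium tartrate
Reagents that add atoms: none
Why: Second Weinreb amide reduction, which delivers the dienal directly at the aldehyde oxidation level without a separate oxidation step.

Step 14
Reactants: 14 3-acetyl-5-[cis-1,4-bis(triethylsilyloxy)cyclohexyl]-1,4-dihydroxypyridin-2(1H)-one; 21 (2E,4E,6R)-6-[(tert-butyldimethylsilyloxy)methyl]octa-2,4-dienal
Product: 23 3-[(2E,4E,6E,8R)-8-[(tert-butyldimethylsilyloxy)methyl]deca-2,4,6-trienoyl]-5-[cis-1,4-bis(triethylsilyloxy)cyclohexyl]-1,4-dihydroxypyridin-2(1H)-one, via aldol adduct 22 (not isolated)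
Conditions: 14, LiN(iPr)2 (3.2 equiv), THF, −78 → −20 °C; 21, −78 °C; AcOH; then TsOH·H2O (cat.), 4 Å MS, CH2Cl2, 0 °C → rt
Reagents that add atoms: none
Why: Aldol condensation through the trilithium salt (N–O, 4-O and the terminal CH2 of the acetyl group), the established polyanion reactivity of 3-acetyl-4-hydroxy heterocycles, in which the terminal carbanion should add to the aldehyde at −78 °C faster than the dienal can be deprotonated at its stereocentre, and mild acid then dehydrates the dienylic carbinol to the E-trienone, so the transient carbinol centre is lost.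

Step 15
Reactants: 23 3-[(2E,4E,6E,8R)-8-[(tert-butyldimethylsilyloxy)methyl]deca-2,4,6-trienoyl]-5-[cis-1,4-bis(triethylsilyloxy)cyclohexyl]-1,4-dihydroxypyridin-2(1H)-one
Product: 24 3-[(2E,4E,6E,8R)-8-(hydroxymethyl)deca-2,4,6-trienoyl]-5-(cis-1,4-dihydroxycyclohexyl)-1,4-dihydroxypyridin-2(1H)-one (target)
Conditions: HF·pyridine, pyridine, THF, 0 °C → rt
Reagents that add atoms: none
Why: Fluoride-mediated cleavage of the primary tert-butyldimethylsilyl and the two triethylsilyl ethers in one operation under pyridine-buffered conditions that the trienone and the tertiary alcohol should tolerate.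

Compound list
1 | L-tyrosine methyl ester | COC(=O)[C@@H](N)Cc1ccc(O)cc1 | starting material
2 | 2,2,6-trimethyl-4H-1,3-dioxin-4-one | CC1=CC(=O)OC(C)(C)O1 | starting material
3 | acetylketene | CC(=O)C=C=O | intermediate (not isolated)
4 | methyl N-(3-oxobutanoyl)-L-tyrosinate | CC(=O)CC(=O)N[C@@H](Cc1ccc(O)cc1)C(=O)OC | intermediate
5 | (S)-3-acetyl-4-hydroxy-5-(4-hydroxybenzyl)-1,5-dihydro-2H-pyrrol-2-one | CC(=O)C1=C(O)[C@H](Cc2ccc(O)cc2)NC1=O | intermediate (key-step precursor)
6 | 3-acetyl-4-hydroxy-5-(4-hydroxyphenyl)pyridin-2(1H)-one | CC(=O)c1c(O)c(-c2ccc(O)cc2)c[nH]c1=O | intermediate (key-step product)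
7 | 3-acetyl-4-hydroxy-5-(1-hydroxy-4-oxocyclohexa-2,5-dien-1-yl)pyridin-2(1H)-one | CC(=O)c1c(O)c(C2(O)C=CC(=O)C=C2)c[nH]c1=O | intermediate
8 | 3-acetyl-4-hydroxy-5-(1-hydroxy-4-oxocyclohexyl)pyridin-2(1H)-one | CC(=O)c1c(O)c(C2(O)CCC(=O)CC2)c[nH]c1=O | intermediate
9 | 3-acetyl-5-(cis-1,4-dihydroxycyclohexyl)-4-hydroxypyridin-2(1H)-one | CC(=O)c1c(O)c([C@]2(O)CC[C@@H](O)CC2)c[nH]c1=O | intermediate
10 | 3-acetyl-5-[cis-1,4-bis(triethylsilyloxy)cyclohexyl]-2,4-bis(triethylsilyloxy)pyridine | CC(=O)c1c(O[Si](CC)(CC)CC)c([C@]2(O[Si](CC)(CC)CC)CC[C@@H](O[Si](CC)(CC)CC)CC2)cnc1O[Si](CC)(CC)CC | intermediate (not isolated)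
11 | 3-acetyl-5-[cis-1,4-bis(triethylsilyloxy)cyclohexyl]-4-hydroxypyridin-2(1H)-one | CC(=O)c1c(O)c([C@]2(O[Si](CC)(CC)CC)CC[C@@H](O[Si](CC)(CC)CC)CC2)c[nH]c1=O | intermediate
12 | 3-acetyl-5-[cis-1,4-bis(triethylsilyloxy)cyclohexyl]-2,4-bis(trimethylsilyloxy)pyridine | CC(=O)c1c(O[Si](C)(C)C)c([C@]2(O[Si](CC)(CC)CC)CC[C@@H](O[Si](CC)(CC)CC)CC2)cnc1O[Si](C)(C)C | intermediate (not isolated)
13 | 3-acetyl-5-[cis-1,4-bis(triethylsilyloxy)cyclohexyl]-2,4-bis(trimethylsilyloxy)pyridine 1-oxide | CC(=O)c1c(O[Si](C)(C)C)c([C@]2(O[Si](CC)(CC)CC)CC[C@@H](O[Si](CC)(CC)CC)CC2)c[n+]([O-])c1O[Si](C)(C)C | intermediate (not isolated)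
14 | 3-acetyl-5-[cis-1,4-bis(triethylsilyloxy)cyclohexyl]-1,4-dihydroxypyridin-2(1H)-one | CC(=O)c1c(O)c([C@]2(O[Si](CC)(CC)CC)CC[C@@H](O[Si](CC)(CC)CC)CC2)cn(O)c1=O | intermediate
15 | butanal | CCCC=O | starting material
16 | (S)-2-(hydroxymethyl)butanal | CC[C@H](C=O)CO | intermediate (not isolated)
17 | (2E,4R)-4-(hydroxymethyl)-N-methoxy-N-methylhex-2-enamide | CC[C@H](/C=C/C(=O)N(C)OC)CO | intermediate
18 | (2E,4R)-4-[(tert-butyldimethylsilyloxy)methyl]-N-methoxy-N-methylhex-2-enamide | CC[C@H](/C=C/C(=O)N(C)OC)CO[Si](C)(C)C(C)(C)C | intermediate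
19 | (2E,4R)-4-[(tert-butyldimethylsilyloxy)methyl]hex-2-enal | CC[C@H](/C=C/C=O)CO[Si](C)(C)C(C)(C)C | intermediate
20 | (2E,4E,6R)-6-[(tert-butyldimethylsilyloxy)methyl]-N-methoxy-N-methylocta-2,4-dienamide | CC[C@H](/C=C/C=C/C(=O)N(C)OC)CO[Si](C)(C)C(C)(C)C | intermediate
21 | (2E,4E,6R)-6-[(tert-butyldimethylsilyloxy)methyl]octa-2,4-dienal | CC[C@H](/C=C/C=C/C=O)CO[Si](C)(C)C(C)(C)C | intermediate
22 | 3-[(4E,6E,8R)-8-[(tert-butyldimethylsilyloxy)methyl]-3-hydroxydeca-4,6-dienoyl]-5-[cis-1,4-bis(triethylsilyloxy)cyclohexyl]-1,4-dihydroxypyridin-2(1H)-one (both carbinol epimers) | CC[C@H](/C=C/C=C/C(O)CC(=O)c1c(O)c([C@]2(O[Si](CC)(CC)CC)CC[C@@H](O[Si](CC)(CC)CC)CC2)cn(O)c1=O)CO[Si](C)(C)C(C)(C)C | intermediate (not isolated)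
23 | 3-[(2E,4E,6E,8R)-8-[(tert-butyldimethylsilyloxy)methyl]deca-2,4,6-trienoyl]-5-[cis-1,4-bis(triethylsilyloxy)cyclohexyl]-1,4-dihydroxypyridin-2(1H)-one | CC[C@H](/C=C/C=C/C=C/C(=O)c1c(O)c([C@]2(O[Si](CC)(CC)CC)CC[C@@H](O[Si](CC)(CC)CC)CC2)cn(O)c1=O)CO[Si](C)(C)C(C)(C)C | intermediate
24 | 3-[(2E,4E,6E,8R)-8-(hydroxymethyl)deca-2,4,6-trienoyl]-5-(cis-1,4-dihydroxycyclohexyl)-1,4-dihydroxypyridin-2(1H)-one | CC[C@H](/C=C/C=C/C=C/C(=O)c1c(O)c([C@]2(O)CC[C@@H](O)CC2)cn(O)c1=O)CO | target

Total step count: 15. Longest linear sequence: 10 steps (steps 1–8, 14 and 15, from L-tyrosine methyl ester); the dienal branch takes 5 steps (steps 9–13).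

Steps most likely to fail

Step 3 (labelled step). The truncated acetyl chain may not be bound productively, so that there is no turnover, or oxygen rebound gives plain benzylic hydroxylation instead of the acyl shift. The fallback uses known chemistry and builds the pyridone without ring expansion. It sets out from 2 and commercial methyl 2-[4-(benzyloxy)phenyl]acetate (COC(=O)Cc1ccc(OCc2ccccc2)cc1). Heating the ester with tert-butoxybis(dimethylamino)methane should give methyl 2-[4-(benzyloxy)phenyl]-3-(dimethylamino)acrylate F1. Amine exchange with NH4OAc in MeOH gives methyl (Z)-3-amino-2-[4-(benzyloxy)phenyl]acrylate F2. Acetoacetylation with 2 in hot toluene gives methyl (Z)-2-[4-(benzyloxy)phenyl]-3-(3-oxobutanamido)acrylate F3. NaOMe in MeOH closes the ring by Dieckmann condensation to 3-acetyl-5-[4-(benzyloxy)phenyl]-4-hydroxypyridin-2(1H)-one F4. Hydrogenolysis (H2, Pd/C) removes the benzyl group, and the sequence comes back to the route at 6.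

Step 8. Oxygen transfer to the pyridine nitrogen may be sluggish, because the nitrogen is deactivated by the acetyl group and flanked by a silyloxy group, and product may be lost through chelation of molybdenum. The fallback replaces direct N-hydroxylation by N-oxidation of a 2-alkoxypyridine and sets out from 11. O-Benzylation of both pyridone oxygens with BnBr/Ag2CO3 in toluene should give 3-acetyl-2,4-bis(benzyloxy)-5-[cis-1,4-bis(triethylsilyloxy)cyclohexyl]pyridine F5. mCPBA in CH2Cl2 oxidises the now ordinary pyridine nitrogen to the 1-oxide F6. Hydrogenolysis of both benzyl ethers (H2, Pd/C, EtOAc, stopped after uptake of two equivalents) unmasks the 1,4-dihydroxy-2-pyridone, and the sequence comes back to the route at 14.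

Step 14. Proton transfer from the dienal to the trianion, reversal of the aldol addition before dehydration, or acid-induced loss of the tertiary silyloxy group during dehydration may erode the condensation. The fallback changes the C=C bond formation to an olefination that needs no dehydration and sets out from 14. The trilithium salt is quenched with ClP(OEt)2 and the phosphonite is oxidised in air to diethyl {2-[5-(cis-1,4-bis(triethylsilyloxy)cyclohexyl)-1,4-dihydroxy-2-oxo-1,2-dihydropyridin-3-yl]-2-oxoethyl}phosphonate F7. Its potassium salt (KOtBu, THF, 0 °C → rt) should olefinate dienal 21 in a Horner–Wadsworth–Emmons reaction, made irreversible by loss of phosphate, and the sequence comes back to the route at 23.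

Further compounds
F1 | step 3 | methyl 2-[4-(benzyloxy)phenyl]-3-(dimethylamino)acrylate (E/Z mixture, geometry not defined) | COC(=O)C(=CN(C)C)c1ccc(OCc2ccccc2)cc1
F2 | step 3 | methyl (Z)-3-amino-2-[4-(benzyloxy)phenyl]acrylate | COC(=O)/C(=C\N)c1ccc(OCc2ccccc2)cc1
F3 | step 3 | methyl (Z)-2-[4-(benzyloxy)phenyl]-3-(3-oxobutanamido)acrylate | COC(=O)/C(=C\NC(=O)CC(C)=O)c1ccc(OCc2ccccc2)cc1
F4 | step 3 | 3-acetyl-5-[4-(benzyloxy)phenyl]-4-hydroxypyridin-2(1H)-one | CC(=O)c1c(O)c(-c2ccc(OCc3ccccc3)cc2)c[nH]c1=O
F5 | step 8 | 3-acetyl-2,4-bis(benzyloxy)-5-[cis-1,4-bis(triethylsilyloxy)cyclohexyl]pyridine | CC(=O)c1c(OCc2ccccc2)c([C@]3(O[Si](CC)(CC)CC)CC[C@@H](O[Si](CC)(CC)CC)CC3)cnc1OCc1ccccc1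
F6 | step 8 | 3-acetyl-2,4-bis(benzyloxy)-5-[cis-1,4-bis(triethylsilyloxy)cyclohexyl]pyridine 1-oxide | CC(=O)c1c(OCc2ccccc2)c([C@]3(O[Si](CC)(CC)CC)CC[C@@H](O[Si](CC)(CC)CC)CC3)c[n+]([O-])c1OCc1ccccc1
F7 | step 14 | diethyl {2-[5-(cis-1,4-bis(triethylsilyloxy)cyclohexyl)-1,4-dihydroxy-2-oxo-1,2-dihydropyridin-3-yl]-2-oxoethyl}phosphonate | CCOP(=O)(CC(=O)c1c(O)c([C@]2(O[Si](CC)(CC)CC)CC[C@@H](O[Si](CC)(CC)CC)CC2)cn(O)c1=O)OCC
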